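Everything rests on cutting two bonds of ring B, C7–C1' and C1–C8. The C6–C7–C8 bridge with its gem-dimethyl carbon C8 then turns out to be an ordinary prenyl group on C5. Aristophenone A thus shrinks to an achiral, dearomatised 3,3,5-triprenylmaclurin: a ring A trione with two identical prenyls on C5, one on C1 and the free catechol. In the forward sense an aromatic prenyltransferase passes a dimethylallyl cation to C7 of one enantiotopic prenyl and enol carbon C1 traps the C8 cation. Ring B, two C–C bonds and the stereocentres C1, C5 and C7 therefore arise in one operation. Each partner is made in one step.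

Key step: step 3

Numbering: bridgeheads C1 and C5, bridge ketone C9, ring A = C1-C2-C3-C4-C5-C9, ring B = C1-C8-C7-C6-C5-C9, C8 = CMe2, C7 = CH(prenyl), C1' = first carbon of the C7 prenyl. The monocyclic precursor carries the same numbers.
Assumption: every β-triketone is drawn as one enol tautomer of a fast equilibrium, CIP and pro-S/Re descriptors refer to the tautomer drawn, and the search for the enzyme variant counts as method development, not as a synthetic step.

Step 1
Reactants: 1 maclurin; 2 prenyl bromide
Product: 5 dearomatised 3,3,5-triprenylmaclurin (achiral), via maclurin borate 3 (not isolated), via triprenyl borate 4 (not isolated)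
Conditions: B(OH)3 (3 equiv), aq. KOH to pH 10, degassed H2O, Ar, 0 °C; 2 (3.3 equiv) added slowly, pH held at 9.5–10 with KOH, 0 °C to rt; cold 1 M HCl to pH 3, EtOAc; reversed-phase chromatography
Reagents that add atoms: prenyl bromide 2, CC(C)=CCBr
Why: Aqueous-base C-prenylation of an acylphloroglucinol (the alkylative dearomatisation used for lupulone-type triketones) puts two prenyls on one former CH carbon and one on the other because water solvates the oxygens of the ambident anion, while the catechol sits as its anionic cyclic borate ester, a mask known to shield catechols from alkylation and air in alkaline water, and is released by brief cold acidification, so that no ketal has to be cleaved with acid next to three prenyl groups that would close onto the enols as chromans.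

Step 2
Reactants: 2 prenyl bromide
Product: 6 dimethylallyl diphosphate (stored as its tris-ammonium salt)
Conditions: (n-Bu4N)3HP2O7 (2 equiv), MeCN, 0 °C to rt; Dowex 50W-X8 (NH4+ form), NH4HCO3 buffer pH 8; cellulose chromatography; lyophilisation
Reagents that add atoms: tris(tetrabutylammonium) hydrogen diphosphate, CCCC[N+](CCCC)(CCCC)CCCC.CCCC[N+](CCCC)(CCCC)CCCC.CCCC[N+](CCCC)(CCCC)CCCC.OP(=O)([O-])OP(=O)([O-])[O-]
Why: SN2 displacement of the primary allylic bromide by the hydrogen diphosphate trianion in dry acetonitrile is the standard preparation of allylic diphosphates, and exchange to the ammonium salt near pH 8 keeps the acid-labile allylic C–O bond intact.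

Step 3
Reactants: 5 dearomatised 3,3,5-triprenylmaclurin; 6 dimethylallyl diphosphate
Product: 8 aristophenone A, via C8 cation 7 (not isolated)
Conditions: UbiA-type aromatic prenyltransferase (variant selected for C1 capture, yeast microsomes), 6 (2 equiv), MgCl2 (10 mM), Tris-HCl pH 7.5, sodium ascorbate, 2% DMSO, Ar, 30 °C; EtOAc extraction at pH 5–6, reversed-phase HPLC
Reagents that add atoms: dimethylallyl diphosphate 6, CC(C)=CCOP(=O)(O)OP(=O)(O)O
Why: Proposed new method: magnesium-assisted loss of diphosphate from 6 inside the active site leaves a dimethylallyl cation, the alkene CH carbon C7 of the pro-S prenyl on C5 adds to it in the Markovnikov sense (bond C7–C1', tertiary cation 7 at C8), and the enol carbon C1 of ring A, folded beneath, bonds to C8 and gives 8 after loss of the enol proton. The closest known reaction type is the prenylation-triggered carbocyclisation that membrane-bound UbiA-type plant aromatic prenyltransferases perform in the biosynthesis of bicyclic polyprenylated acylphloroglucinols; a catalyst that steers capture to C1 of this aroyl substrate still has to be mined from Garcinia or Clusia transcriptomes or evolved from such an enzyme. Ring B closes as a six-membered carbocycle by 6-(enolexo) capture of a planar tertiary cation through a chair-like array. C5 becomes stereogenic through the choice of the pocket between the two enantiotopic prenyls, C7 is set by delivery of the cation to the Re face of that alkene, which places the new side chain equatorial on the chair, and C1 follows from C5 because the three-atom tether C6–C7–C8 reaches ring A only on the face from which it starts. The step needs enantiotopic-group and alkene-face selection, capture at C1 and not at C3 or at the oxygens on C4 and C9, and no direct prenyl transfer to C1, to the C1 prenyl or to the catechol; the substrate supplies only the Markovnikov bias of its trisubstituted alkene, the tether geometry and a C1 that is less encumbered than the chelated, aroyl-bearing C3, so the rest must come from the protein.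

Compound list
1 | maclurin, (3,4-dihydroxyphenyl)(2,4,6-trihydroxyphenyl)methanone | O=C(c1ccc(O)c(O)c1)c1c(O)cc(O)cc1O | starting material
2 | prenyl bromide, 1-bromo-3-methylbut-2-ene | CC(C)=CCBr | starting material
3 | maclurin borate, potassium salt of the cyclic dihydroxyborate ester across O3' and O4' (phloroglucinol ring drawn un-ionised) | [K+].O=C(c1ccc2c(c1)O[B-](O)(O)O2)c1c(O)cc(O)cc1O | intermediate
4 | triprenyl borate, the same borate ester of compound 5 | [K+].CC(C)=CCC1=C(O)C(C(=O)c2ccc3c(c2)O[B-](O)(O)O3)=C(O)C(CC=C(C)C)(CC=C(C)C)C1=O | intermediate
5 | dearomatised 3,3,5-triprenylmaclurin, 4-(3,4-dihydroxybenzoyl)-3,5-dihydroxy-2,6,6-tris(3-methylbut-2-enyl)cyclohexa-2,4-dien-1-one; achiral; the prenyls sit on the two former CH carbons of the phloroglucinol ring (C5 twice, C1 once in the numbering above) | CC(C)=CCC1=C(O)C(C(=O)c2ccc(O)c(O)c2)=C(O)C(CC=C(C)C)(CC=C(C)C)C1=O | intermediate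
6 | dimethylallyl diphosphate (drawn as the free acid, handled as the tris-ammonium salt) | CC(C)=CCOP(=O)(O)OP(=O)(O)O | intermediate
7 | enzyme-bound tertiary C8 cation, (5R,7R), C7–C1' bond already formed | CC(C)=CC[C@@H]([C+](C)C)C[C@]1(CC=C(C)C)C(=O)C(CC=C(C)C)=C(O)C(C(=O)c2ccc(O)c(O)c2)=C1O | intermediate
8 | aristophenone A, (1S,5S,7R)-3-(3,4-dihydroxybenzoyl)-4-hydroxy-8,8-dimethyl-1,5,7-tris(3-methylbut-2-enyl)bicyclo[3.3.1]non-3-ene-2,9-dione; C7 prenyl equatorial on chair ring B, on the same side of ring B as the two bridgehead prenyls | CC(C)=CC[C@@H]1C[C@]2(CC=C(C)C)C(=O)[C@@](CC=C(C)C)(C(=O)C(C(=O)c3ccc(O)c(O)c3)=C2O)C1(C)C | target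

Total step count: 3. Longest linear sequence: 2 steps (1 to 5 to 8, or 2 to 6 to 8).

Steps most likely to fail

1. Step 3.
- **What may go wrong:**
  - No variant may fold ring A under the C8 cation. The cation is then quenched by water or by the oxygens on C4 and C9, or it is captured at C3.
  - Plain prenyl transfer to C1 or to the catechol ring may take over.
  - The enantiotopic prenyls may be told apart only weakly.
  - A membrane-bound enzyme and a greasy substrate may limit turnover.
- **Fallback:** it uses known chemistry with chiral-pool control in place of the protein, sets out from 1 and returns at 8. Maclurin 1 is heated with HC(OEt)3 and Amberlyst 15 in toluene, with removal of ethanol, to give the catechol ethyl orthoformate F1. Two C-prenylations with 2 in cold aqueous KOH give the aromatic 3,5-diprenyl orthoformate F2. Purchased (S)-lavandulol is converted by Appel iodination (I2, PPh3, imidazole, CH2Cl2) into (S)-lavandulyl iodide F3. Alkylative dearomatisation of F2 with F3 and LiN(SiMe3)2 in THF gives the masked C5-lavandulyl trione F4 together with its C5 epimer. Cold 0.1 M HCl in aqueous THF followed by NaHCO3 frees the catechol, and chromatography at this stage should deliver the single (5S,7R) lavandulyl trione F5. In formic acid at room temperature the isopropenyl group of F5 is protonated to the same cation 7, which C1 captures to give 8. This acid-mediated cation–enol cyclisation is established for the benzoyl analogue of this ring system. In this fallback C7 comes from the chiral pool, C5 from the separation and C1 from the tether.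

2. Step 1.
- **What may go wrong:**
  - The third, dearomatising alkylation may stall at the moderate pH that the borate ester needs.
  - A fourth prenylation may occur at C1.
  - O-prenylation may occur on ring A.
  - The catechol may partly escape from the borate ester and then be alkylated or air-oxidised.
- **Fallback:** it uses an isolable covalent mask in place of the transient one, sets out from 1 and returns at 5. The catechol ethyl orthoformate F1, made as above, is stable to strong base. The three prenylations can therefore be run with 2 in 2 M KOH at 0 °C, the classical strongly basic regime, to give the masked triprenyl trione F6. Cold 0.1 M HCl in aqueous THF followed by NaHCO3 then removes the orthoester. This hydrolysis runs far faster than protonation of a trisubstituted alkene, so the prenyl groups should stay open.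

3. Step 2.
- **What may go wrong:**
  - The allylic diphosphate may solvolyse or eliminate during ion exchange, chromatography or freeze-drying.
  - Inorganic diphosphate may be carried over, which binds magnesium and slows the enzyme of step 3.
- **Fallback:** it forms the P–O–P bond enzymatically in place of displacement by diphosphate, sets out from 2 and returns at 6. Bromide 2 is displaced with (n-Bu4N)2HPO4 in MeCN to give the much sturdier dimethylallyl monophosphate F7. An isopentenyl phosphate kinase with ATP and MgCl2 phosphorylates F7 to 6 directly in the buffer of step 3. The labile diphosphate is thus made as it is consumed and is never isolated.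

Further compounds
F1 | step 3 | catechol ethyl orthoformate of maclurin, (2-ethoxy-1,3-benzodioxol-5-yl)(2,4,6-trihydroxyphenyl)methanone, racemic at the orthoester carbon | CCOC1Oc2ccc(cc2O1)C(=O)c1c(O)cc(O)cc1O
F2 | step 3 | aromatic 3,5-diprenyl orthoformate | CCOC1Oc2ccc(cc2O1)C(=O)c1c(O)c(CC=C(C)C)c(O)c(CC=C(C)C)c1O
F3 | step 3 | (S)-lavandulyl iodide | CC(C)=CC[C@@H](C(C)=C)CI
F4 | step 3 | masked C5-lavandulyl trione, (5S,7R), mixture at the orthoester carbon | CC(C)=CC[C@@H](C(C)=C)C[C@]1(CC=C(C)C)C(=O)C(CC=C(C)C)=C(O)C(C(=O)c2ccc3OC(OCC)Oc3c2)=C1O
F5 | step 3 | (5S,7R) lavandulyl trione with free catechol | CC(C)=CC[C@@H](C(C)=C)C[C@]1(CC=C(C)C)C(=O)C(CC=C(C)C)=C(O)C(C(=O)c2ccc(O)c(O)c2)=C1O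
F6 | step 1 | masked triprenyl trione, ethyl orthoformate of 5 | CCOC1Oc2ccc(cc2O1)C(=O)C1=C(O)C(CC=C(C)C)(CC=C(C)C)C(=O)C(CC=C(C)C)=C1O
F7 | step 2 | dimethylallyl monophosphate | CC(C)=CCOP(=O)(O)O
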